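**Assumption:** squamatic acid has no stereocentres (the SMILES contains none), so no enantiocontrol is needed. The two stereocentres in the Michael–Dieckmann intermediates (3 and 10) are racemic and are destroyed on aromatisation.

## Retrosynthetic overview
1. Squamatic acid ⇐ hydrogenolysis of two Bn groups (ring-A OBn, ring-B CO2Bn) ⇐ Pinnick oxidation of the ring-A 3-CHO, which is a masked 3-COOH.
2. The depside ester bond is the late convergent coupling: ring-A acid **8** (2-OBn, 3-CHO, 4-OMe, 6-Me) plus ring-B phenol **13** (benzyl 3-methyl-β-orsellinate, free 4-OH).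
3. Each benzene ring is built de novo: a Michael/Dieckmann annulation of a β-keto ester with methyl crotonate, then dehydrogenative aromatisation (ring A in steps 1–2, ring B in steps 8–9).
4. Ring A is then 4-O-methylated and formylated at C3, directed by the only free ortho position of the chelated phenol. Ring B gets its C3-methyl from methyl 3-oxopentanoate, made by Weiler γ-methylation of methyl acetoacetate.

## Forward route

**Fragment A (ring A acid)**

**Step 1**
Reactants: **1** methyl acetoacetate; **2** methyl (E)-crotonate
Product: **3** methyl 6-methyl-2,4-dioxocyclohexane-1-carboxylate (racemic, largely enol)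
Conditions: NaOMe (2.2 equiv), MeOH, reflux; then aq. HCl
Reagents that add atoms: none
Why: Michael addition of the acetoacetate enolate to crotonate, then Dieckmann/Claisen closure of the acetyl-CH3 enolate onto the distal ester, forms the six-membered ring; the stereocentres are racemic and erased in step 2.

**Step 2**
Reactants: **3**
Product: **4** methyl orsellinate (methyl 2,4-dihydroxy-6-methylbenzoate)
Conditions: Br2 (1.0 equiv), CHCl3, 0 °C; then Et3N, 0 °C → rt
Reagents that add atoms: none (Br is lost as HBr)
Why: α-Bromination at the enolic C1 followed by E2 loss of HBr and tautomerisation gives the aromatic resorcylate (dehydrogenative aromatisation); only one equivalent of Br2 is used to avoid ring bromination.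

**Step 3**
Reactants: **4**; MeI
Product: **5** methyl 2-hydroxy-4-methoxy-6-methylbenzoate
Conditions: MeI (1.05 equiv), K2CO3, acetone, reflux
Reagents that add atoms: methyl iodide, CI
Why: Williamson O-methylation is selective for the free 4-OH because the 2-OH is locked by a hydrogen bond to the ester C=O.

**Step 4**
Reactants: **5**; paraformaldehyde
Product: **6** methyl 3-formyl-2-hydroxy-4-methoxy-6-methylbenzoate
Conditions: MgCl2, Et3N, (CH2O)n, MeCN, reflux
Reagents that add atoms: formaldehyde, C=O
Why: Casnati–Skattebøl Mg-phenoxide ortho-formylation can only occur at C3, the sole free position ortho to the OH, so regiochemistry is forced.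

**Step 5**
Reactants: **6**; BnBr
Product: **7** methyl 2-benzyloxy-3-formyl-4-methoxy-6-methylbenzoate
Conditions: BnBr, K2CO3, DMF, 50 °C
Reagents that add atoms: benzyl bromide, BrCc1ccccc1
Why: Williamson etherification of the aldehyde-chelated phenol gives the hydrogenolysis-labile Bn ether.

**Step 6**
Reactants: **7**
Product: **8** 2-benzyloxy-3-formyl-4-methoxy-6-methylbenzoic acid
Conditions: LiI, pyridine, reflux; then cold 1 M HCl
Reagents that add atoms: none
Why: SN2 demethylation at the ester methyl carbon is insensitive to the 2,6-disubstitution that blocks saponification, and the CHO, OBn and ArOMe groups survive.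

**Fragment B (ring B phenol)**

**Step 7**
Reactants: **1**; MeI
Product: **9** methyl 3-oxopentanoate
Conditions: NaH, THF, 0 °C; then n-BuLi, −10 °C; then MeI; aq. NH4Cl
Reagents that add atoms: methyl iodide, CI
Why: the Weiler dianion alkylates at the more nucleophilic γ-carbon (Weiler alkylation), which supplies the carbon that becomes the ring-B C3-methyl.

**Step 8**
Reactants: **9**; **2**
Product: **10** methyl 3,6-dimethyl-2,4-dioxocyclohexane-1-carboxylate (racemic)
Conditions: NaOMe (2.2 equiv), MeOH, reflux; then aq. HCl
Reagents that add atoms: none
Why: Michael/Dieckmann annulation as in step 1; the propionyl CH2 closes the ring, placing the methyl between the two future oxygens.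

**Step 9**
Reactants: **10**
Product: **11** methyl 2,4-dihydroxy-3,6-dimethylbenzoate
Conditions: Br2 (1.0 equiv), CHCl3, 0 °C; then Et3N, 0 °C → rt
Reagents that add atoms: none
Why: bromination/dehydrobromination aromatisation as in step 2.

**Step 10**
Reactants: **11**; KOH/H2O
Product: **12** 2,4-dihydroxy-3,6-dimethylbenzoic acid
Conditions: KOH (aq., 10 equiv), reflux, N2; then cold 2 M HCl
Reagents that add atoms: potassium hydroxide, [K+].[OH-] (its oxygen ends up in the COOH; water is the solvent)
Why: saponification of the hindered resorcylate ester; the carboxylate resists decarboxylation under basic conditions.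

**Step 11**
Reactants: **12**; BnBr
Product: **13** benzyl 2,4-dihydroxy-3,6-dimethylbenzoate
Conditions: BnBr, NaHCO3, DMF, rt
Reagents that add atoms: benzyl bromide, BrCc1ccccc1
Why: at bicarbonate basicity only the carboxylate is alkylated (SN2), giving a hydrogenolytically removable ester.

**Convergent coupling and endgame**

**Step 12**
Reactants: **8**; **13**
Product: **14** benzyl 4-[(2-benzyloxy-3-formyl-4-methoxy-6-methylbenzoyl)oxy]-2-hydroxy-3,6-dimethylbenzoate
Conditions: (i) (COCl)2, cat. DMF, CH2Cl2, 0 °C → rt; (ii) **13**, pyridine, cat. DMAP, CH2Cl2, 0 °C → rt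
Reagents that add atoms: none (the acyl chloride is an intermediate; Cl is lost)
Why: Schotten–Baumann-type acylation occurs selectively at the unchelated 4-OH, because the 2-OH is hydrogen-bonded to the benzyl ester C=O; this forms the depside bond.

**Step 13**
Reactants: **14**
Product: **15** benzyl 4-[(2-benzyloxy-3-carboxy-4-methoxy-6-methylbenzoyl)oxy]-2-hydroxy-3,6-dimethylbenzoate
Conditions: NaClO2, NaH2PO4, 2-methylbut-2-ene, t-BuOH/H2O, rt
Reagents that add atoms: sodium chlorite, [Na+].[O-]Cl=O (supplies the oxygen of the new COOH)
Why: Pinnick oxidation converts the aryl aldehyde to the acid under mildly acidic buffer, so the aryl ester and benzyl ester survive; the alkene scavenges HOCl and prevents ring chlorination.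

**Step 14**
Reactants: **15**; H2
Product: **16** squamatic acid
Conditions: H2 (1 atm), 10% Pd/C, THF/EtOAc, rt
Reagents that add atoms: none (H2 only adds hydrogen; toluene is lost)
Why: hydrogenolysis removes the ring-B benzyl ester and the ring-A benzyl ether together, and the diaryl ester is untouched.

## Compound list
1 | methyl acetoacetate | CC(=O)CC(=O)OC | starting material
2 | methyl (E)-crotonate | C/C=C/C(=O)OC | starting material
3 | methyl 6-methyl-2,4-dioxocyclohexane-1-carboxylate (racemic, no stereo defined) | COC(=O)C1C(=O)CC(=O)CC1C | intermediate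
4 | methyl orsellinate | COC(=O)c1c(C)cc(O)cc1O | intermediate
5 | methyl 2-hydroxy-4-methoxy-6-methylbenzoate | COC(=O)c1c(C)cc(OC)cc1O | intermediate
6 | methyl 3-formyl-2-hydroxy-4-methoxy-6-methylbenzoate | COC(=O)c1c(C)cc(OC)c(C=O)c1O | intermediate
7 | methyl 2-benzyloxy-3-formyl-4-methoxy-6-methylbenzoate | COC(=O)c1c(C)cc(OC)c(C=O)c1OCc1ccccc1 | intermediate
8 | 2-benzyloxy-3-formyl-4-methoxy-6-methylbenzoic acid | OC(=O)c1c(C)cc(OC)c(C=O)c1OCc1ccccc1 | intermediate
9 | methyl 3-oxopentanoate | CCC(=O)CC(=O)OC | intermediate
10 | methyl 3,6-dimethyl-2,4-dioxocyclohexane-1-carboxylate (racemic) | COC(=O)C1C(=O)C(C)C(=O)CC1C | intermediate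
11 | methyl 2,4-dihydroxy-3,6-dimethylbenzoate | COC(=O)c1c(C)cc(O)c(C)c1O | intermediate
12 | 2,4-dihydroxy-3,6-dimethylbenzoic acid | OC(=O)c1c(C)cc(O)c(C)c1O | intermediate
13 | benzyl 2,4-dihydroxy-3,6-dimethylbenzoate | O=C(OCc1ccccc1)c1c(C)cc(O)c(C)c1O | intermediate
14 | protected depside aldehyde | O=Cc1c(OC)cc(C)c(C(=O)Oc2cc(C)c(C(=O)OCc3ccccc3)c(O)c2C)c1OCc1ccccc1 | intermediate
15 | protected depside acid | OC(=O)c1c(OC)cc(C)c(C(=O)Oc2cc(C)c(C(=O)OCc3ccccc3)c(O)c2C)c1OCc1ccccc1 | intermediate
16 | squamatic acid | COc1cc(C)c(C(=O)Oc2cc(C)c(C(=O)O)c(O)c2C)c(O)c1C(=O)O | target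

## Totals
- Total steps: 14.
- Longest linear sequence: 9 (steps 1–6, then 12–14), which is 64% of the total.

## Three steps most likely to fail, with fallbacks

1. **Step 4 (Casnati formylation of an ester-chelated phenol).** Reactivity may be low because the OH is hydrogen-bonded to the ester.
   Fallback: change the order. Couple 2-O-benzyl-4-O-methylorsellinic acid (no C3 substituent, less hindered) with **13**, remove the ring-A Bn, then do the Mg-directed formylation on the depside. Ring B has no free ortho position, so the regiochemistry is still forced.

2. **Step 6 (LiI cleavage of the hindered methyl ester).** Competing cleavage of the Bn ether or the ArOMe is possible.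
   Fallback: change the protecting strategy. Hydrolyse ester **5** early (KOH), make the allyl ester, then run formylation and benzylation, and remove the allyl ester with Pd(0)/morpholine to give **8**.

3. **Step 12 (acylation of the 4-OH of 13 with hindered acid chloride 8).** The 2,6-disubstituted acyl chloride may be slow, or the ortho-CHO may interfere.
   Fallback: use the ring-A acid without the CHO (2-O-benzyl-4-O-methylorsellinic acid) and do the C3 formylation and Pinnick oxidation after coupling, as in the fallback for step 4.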